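The 17-membered ring is disconnected at the bond between the ortho carbon of ring D (the unsubstituted ortho-phenylene ring, next to its diaryl ether oxygen) and the neighbouring CH2 of the two-carbon bridge to ring A. A one-pot hydroboration and intramolecular B-alkyl Suzuki–Miyaura coupling forms this C(sp3)–C(sp2) bond and closes the macrocycle in one operation. It exploits that this ring D carbon can be carried as a C–Cl bond that stays silent until a dialkylbiarylphosphine catalyst is used, and the bridge as a vinyl group on ring A. The precursor is an open chain of four arenes with vinyl on ring A and chlorine on ring D.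

Key step: step 6

Remark: ring A is the ring with two OH and one aryloxy group, ring B the para-phenylene ring, ring C the ring with one OH, ring D the unsubstituted ortho-phenylene ring. The target has no stereocenter. Compounds 1, 2, 5 and 6 are taken as commercially available.

Step 1
Reactants: 1 3-hydroxy-4,5-dimethoxybenzaldehyde; 2 (4-iodophenyl)boronic acid
Product: 3 3-(4-iodophenoxy)-4,5-dimethoxybenzaldehyde
Conditions: Cu(OAc)2 (20 mol %), pyridine, 4 Å MS, CH2Cl2, O2 (1 atm), rt
Reagents that add atoms: none
Why: Chan–Lam oxidative O-arylation joins the phenol of 1 to the arylboronic acid 2 at room temperature, where the aryl iodide and the aldehyde should stay untouched.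

Step 2
Reactants: 3 3-(4-iodophenoxy)-4,5-dimethoxybenzaldehyde
Product: 4 5-ethenyl-1-(4-iodophenoxy)-2,3-dimethoxybenzene
Conditions: Ph3PCH3Br, KOtBu, THF, 0 °C to rt
Reagents that add atoms: methyltriphenylphosphonium bromide, C[P+](c1ccccc1)(c1ccccc1)c1ccccc1.[Br-]
Why: Wittig methylenation of the aromatic aldehyde with the non-stabilized ylide, generated with KOtBu so that no halogen–metal exchange can occur at the aryl iodide.

Step 3
Reactants: 5 2-fluoro-3-methoxybenzaldehyde; 6 2-chlorophenol
Product: 7 2-(2-chlorophenoxy)-3-methoxybenzaldehyde
Conditions: K2CO3, DMAc, 130 °C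
Reagents that add atoms: none
Why: Nucleophilic aromatic substitution (SNAr), in which the phenoxide of 6 displaces the fluoride of 5 that the ortho formyl group activates, while the chloride on the unactivated ring is inert.

Step 4
Reactants: 7 2-(2-chlorophenoxy)-3-methoxybenzaldehyde
Product: 8 2-(2-chlorophenoxy)-1-ethenyl-3-methoxybenzene
Conditions: Ph3PCH3Br, KOtBu, THF, 0 °C to rt
Reagents that add atoms: methyltriphenylphosphonium bromide, C[P+](c1ccccc1)(c1ccccc1)c1ccccc1.[Br-]
Why: Wittig methylenation of the aldehyde, which the aryl chloride and both ether types tolerate.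

Step 5
Reactants: 8 2-(2-chlorophenoxy)-1-ethenyl-3-methoxybenzene; 4 5-ethenyl-1-(4-iodophenoxy)-2,3-dimethoxybenzene
Product: 10 2-(2-chlorophenoxy)-1-{2-[4-(5-ethenyl-2,3-dimethoxyphenoxy)phenyl]ethyl}-3-methoxybenzene, via alkylborane 9 (not isolated)
Conditions: 8, 9-BBN, THF, rt; then H2O, 4, Pd(dppf)Cl2 (5 mol %), AsPh3, Cs2CO3, DMF, rt
Reagents that add atoms: 9-borabicyclo[3.3.1]nonane (9-BBN), B1C2CCCC1CCC2 (its boron and carbons stay only in intermediate 9; product 10 keeps one hydrogen from it)
Why: Intermolecular B-alkyl Suzuki–Miyaura coupling, in which anti-Markovnikov hydroboration of 8 gives a primary alkylborane that couples at room temperature with the aryl iodide of 4, while the aryl chloride is not activated by this catalyst and Heck reaction of the vinyl group of 4 should be slow.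

Step 6
Reactants: 10 2-(2-chlorophenoxy)-1-{2-[4-(5-ethenyl-2,3-dimethoxyphenoxy)phenyl]ethyl}-3-methoxybenzene
Product: 12 tri-O-methyl ether of the target (17-membered macrocycle with OMe in place of each of the three OH groups), via alkylborane 11 (not isolated)
Conditions: 9-BBN, THF, rt to 50 °C; then H2O; then added over 12 h by syringe pump to Pd(OAc)2 (15 mol %), SPhos, K3PO4, THF/H2O, 70 °C, 2 mM final concentration
Reagents that add atoms: 9-borabicyclo[3.3.1]nonane (9-BBN), B1C2CCCC1CCC2 (its boron and carbons stay only in intermediate 11; product 12 keeps one hydrogen from it)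
Why: 9-BBN adds to the vinyl group on ring A with boron at the terminal carbon (anti-Markovnikov hydroboration), and the base turns alkylborane 11 into a borate. Zerovalent palladium carrying the electron-rich biaryl phosphine SPhos inserts into the C–Cl bond of ring D, the alkyl group passes from boron to palladium within the same molecule, and reductive elimination forms the ring D carbon–CH2 bond. The closest known reaction type is the B-alkyl Suzuki–Miyaura macrocyclization, combined with the aryl chloride activation by dialkylbiaryl phosphines known for intermolecular B-alkyl couplings. The 17-membered ring is closed end to end by this intramolecular cross-coupling through a palladacycle that contracts on reductive elimination, and no stereocenter is formed. The step needs ring closure to win over oligomerization and boron at the terminal instead of the benzylic carbon; slow addition at high dilution, the bent ortho-linked diaryl ether at rings C and D and the steric demand of 9-BBN should secure both.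

Step 7
Reactants: 12 tri-O-methyl ether of the target
Product: 13 CNP0290892.0 (target)
Conditions: BBr3, CH2Cl2, −78 °C to rt; then H2O
Reagents that add atoms: none
Why: BBr3 demethylation cleaves the three aryl methyl ethers by Lewis acid activation and bromide attack at methyl, while the diaryl ethers and the ethano bridges are stable under these conditions.

Compound list
1 | 3-hydroxy-4,5-dimethoxybenzaldehyde | O=Cc1cc(O)c(OC)c(OC)c1 | starting material
2 | (4-iodophenyl)boronic acid | OB(O)c1ccc(I)cc1 | starting material
3 | 3-(4-iodophenoxy)-4,5-dimethoxybenzaldehyde | O=Cc1cc(OC)c(OC)c(Oc2ccc(I)cc2)c1 | intermediate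
4 | 5-ethenyl-1-(4-iodophenoxy)-2,3-dimethoxybenzene | C=Cc1cc(OC)c(OC)c(Oc2ccc(I)cc2)c1 | intermediate
5 | 2-fluoro-3-methoxybenzaldehyde | O=Cc1cccc(OC)c1F | starting material
6 | 2-chlorophenol | Oc1ccccc1Cl | starting material
7 | 2-(2-chlorophenoxy)-3-methoxybenzaldehyde | O=Cc1cccc(OC)c1Oc1ccccc1Cl | intermediate
8 | 2-(2-chlorophenoxy)-1-ethenyl-3-methoxybenzene | C=Cc1cccc(OC)c1Oc1ccccc1Cl | intermediate
9 | 9-{2-[2-(2-chlorophenoxy)-3-methoxyphenyl]ethyl}-9-borabicyclo[3.3.1]nonane | COc1cccc(CCB2C3CCCC2CCC3)c1Oc1ccccc1Cl | intermediate
10 | 2-(2-chlorophenoxy)-1-{2-[4-(5-ethenyl-2,3-dimethoxyphenoxy)phenyl]ethyl}-3-methoxybenzene | C=Cc1cc(OC)c(OC)c(Oc2ccc(CCc3cccc(OC)c3Oc3ccccc3Cl)cc2)c1 | intermediate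
11 | 9-{2-[3-(4-{2-[2-(2-chlorophenoxy)-3-methoxyphenyl]ethyl}phenoxy)-4,5-dimethoxyphenyl]ethyl}-9-borabicyclo[3.3.1]nonane | COc1cc(CCB2C3CCCC2CCC3)cc(Oc2ccc(CCc3cccc(OC)c3Oc3ccccc3Cl)cc2)c1OC | intermediate
12 | tri-O-methyl ether of the target (17-membered macrocycle, two OMe on ring A, one OMe on ring C) | COc1cc2cc(c1OC)Oc1ccc(cc1)CCc1cccc(OC)c1Oc1ccccc1CC2 | intermediate
13 | CNP0290892.0 | Oc1cc2cc(c1O)Oc1ccc(cc1)CCc1cccc(O)c1Oc1ccccc1CC2 | target

Total step count: 7. Longest linear sequence: 5 steps (steps 3, 4, 5, 6, 7, or equally steps 1, 2, 5, 6, 7).

Steps most likely to fail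

Step 6. Intermolecular coupling of the alkylborane may outrun ring closure and give oligomers. Oxidative addition at the hindered, electron-rich C–Cl bond may also be so slow that the alkylborane is lost by protodeboronation. The fallback sets out from 10 and forms the same ring D carbon–carbon bond by a Heck macrocyclization (Pd2(dba)3, P(t-Bu)3, Cs2CO3, dioxane, 110 °C, high dilution). Arylation at the terminal vinyl carbon should give the macrocyclic (E)-stilbene tri-O-methyl ether F1. Hydrogenation of the stilbene double bond (H2, Pd/C, EtOAc) should then give 12, where the fallback comes back to the route.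

Step 3. Addition of the hindered, weakly nucleophilic phenoxide to a fluoride activated by only one formyl group and flanked by a methoxy group may be sluggish, and the aldehyde may degrade under base at the temperature required. The fallback sets out from 6 and replaces the addition–elimination pathway by a Cu-catalysed Ullmann-type C–O coupling with commercially available 2-bromo-3-methoxybenzaldehyde (CuI, picolinic acid, K3PO4, DMSO, 90 °C). This should give 7 directly, where the fallback comes back to the route; no new compound is made (F0).

Step 5. Heck arylation of the vinyl group of 4, or hydroboration of it by residual 9-BBN, may compete with the cross-coupling and lead to oligomers. The fallback sets out from 3, which carries the future vinyl group masked as the aldehyde, and from alkylborane 9 prepared as before. B-alkyl Suzuki–Miyaura coupling under the same Pd(dppf)Cl2 conditions should give the open-chain aldehyde 3-(4-{2-[2-(2-chlorophenoxy)-3-methoxyphenyl]ethyl}phenoxy)-4,5-dimethoxybenzaldehyde F2. Wittig methylenation (Ph3PCH3Br, KOtBu, THF) should then give 10, where the fallback comes back to the route.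

Further compounds
F1 | step 6 | macrocyclic (E)-stilbene tri-O-methyl ether (double bond between ring D and ring A in place of the ethano bridge of 12) | COc1cc2cc(c1OC)Oc1ccc(cc1)CCc1cccc(OC)c1Oc1ccccc1/C=C/2
F0 | step 3 | none | none
F2 | step 5 | 3-(4-{2-[2-(2-chlorophenoxy)-3-methoxyphenyl]ethyl}phenoxy)-4,5-dimethoxybenzaldehyde | O=Cc1cc(OC)c(OC)c(Oc2ccc(CCc3cccc(OC)c3Oc3ccccc3Cl)cc2)c1
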